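## Retrosynthetic overview

1. Ring C is not coupled as an acid but grown last: the terminal 2-hydroxy-4-methoxy-6-methylbenzoate is disconnected by a [4+2] benzannulation into an aryl but-2-ynoate of the ring A–ring B didepside and a 1,1,3-trioxygenated butadiene (the new step).
2. The but-2-ynoate comes from O-acylation of the only unchelated phenol of the ring A–ring B didepside with but-2-ynoic acid.
3. The didepside is cut at the ring A–ring B ester into methyl orsellinate (ring A) and 4-O-benzyl-2-O-methylorsellinic acid (ring B); the ring B acid is made from methyl orsellinate by benzylation, methylation and hydrolysis.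
4. Order of ring formation: rings A and B are bought as aromatic rings (both from methyl orsellinate) and joined first; ring C is the only ring that is built, in the last step.

Assumption: the target has no stereocentre and no stereogenic double bond (it is achiral), so the "single enantiomer" is the compound as drawn and no stereocontrol is needed.

## Route

Step 1
Reactants: 1 methyl 2,4-dihydroxy-6-methylbenzoate (methyl orsellinate)
Product: 2 methyl 4-(benzyloxy)-2-hydroxy-6-methylbenzoate
Conditions: BnBr (1.05 equiv), K2CO3 (1.2 equiv), acetone, 56 °C, 8 h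
Reagents that add atoms: benzyl bromide, BrCc1ccccc1
Why: Williamson ether synthesis; only the 4-OH reacts because the 2-OH is hydrogen-bonded to the ester carbonyl and is far less acidic and nucleophilic.

Step 2
Reactants: 2 methyl 4-(benzyloxy)-2-hydroxy-6-methylbenzoate
Product: 3 methyl 4-(benzyloxy)-2-methoxy-6-methylbenzoate
Conditions: MeI (3 equiv), K2CO3 (3 equiv), DMF, 60 °C, 12 h
Reagents that add atoms: iodomethane, CI
Why: Williamson O-methylation; excess MeI in a polar aprotic solvent overcomes the low reactivity of the chelated phenol, and nothing else in 2 can be alkylated.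

Step 3
Reactants: 3 methyl 4-(benzyloxy)-2-methoxy-6-methylbenzoate
Product: 5 4-(benzyloxy)-2-methoxy-6-methylbenzoic acid, via potassium carboxylate 4 (not isolated)
Conditions: KOH (10 equiv), DMSO/H2O (4:1), 90 °C, 6 h; then 2 M HCl, 0 °C, pH 2
Reagents that add atoms: potassium hydroxide, [K+].[OH-]
Why: Saponification (acyl–oxygen cleavage) of the di-ortho-substituted ester by poorly solvated hydroxide in aqueous DMSO; cold acidification avoids decarboxylation, and the benzyl and methyl ethers are inert.

Step 4
Reactants: 5 4-(benzyloxy)-2-methoxy-6-methylbenzoic acid; 1 methyl 2,4-dihydroxy-6-methylbenzoate (1.1 equiv)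
Product: 7 methyl 4-{[4-(benzyloxy)-2-methoxy-6-methylbenzoyl]oxy}-2-hydroxy-6-methylbenzoate, via mixed trifluoroacetic anhydride 6 (not isolated)
Conditions: (CF3CO)2O (4 equiv), PhMe, 23 °C, 4 h; aq. NaHCO3 work-up
Reagents that add atoms: none
Why: Mixed-anhydride esterification; the acylium-like mixed anhydride 6 tolerates the two ortho substituents of the acid and acylates only the unchelated 4-OH of 1.

Step 5
Reactants: 7 methyl 4-{[4-(benzyloxy)-2-methoxy-6-methylbenzoyl]oxy}-2-hydroxy-6-methylbenzoate
Product: 8 methyl 2-hydroxy-4-[(4-hydroxy-2-methoxy-6-methylbenzoyl)oxy]-6-methylbenzoate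
Conditions: H2 (1 atm), 10% Pd/C, EtOAc, 23 °C, 3 h
Reagents that add atoms: none
Why: Catalytic hydrogenolysis of the benzyl ether; the aryl ester, the methyl ester and the arenes are untouched under these neutral conditions.

Step 6
Reactants: 8 methyl 2-hydroxy-4-[(4-hydroxy-2-methoxy-6-methylbenzoyl)oxy]-6-methylbenzoate; 9 but-2-ynoic acid (1.1 equiv)
Product: 11 methyl 4-{[4-(but-2-ynoyloxy)-2-methoxy-6-methylbenzoyl]oxy}-2-hydroxy-6-methylbenzoate, via O-acylisourea 10 (not isolated)
Conditions: N,N'-dicyclohexylcarbodiimide (1.15 equiv), 4-(dimethylamino)pyridine (5 mol %), CH2Cl2, 0 °C, 2 h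
Reagents that add atoms: none
Why: Steglich esterification of an unhindered acid at the only unchelated phenol (ring B 4-OH); low temperature and catalytic base keep the ynoate from isomerising to the allenoate.

Step 7
Reactants: 12 methyl (2E)-3-methoxybut-2-enoate
Product: 14 (1E)-1,3-dimethoxy-1-(trimethylsilyloxy)buta-1,3-diene, via lithium dienolate 13 (not isolated)
Conditions: LiN(iPr)2 (1.1 equiv), THF, −78 °C, 1 h; Me3SiCl (1.3 equiv), −78 → 0 °C; pentane, filtration, bulb-to-bulb distillation
Reagents that add atoms: chlorotrimethylsilane, C[Si](C)(C)Cl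
Why: γ-Deprotonation of the vinylogous ester gives the extended dienolate, which is O-silylated (silyl ketene acetal formation); the C1 geometry (mainly 1E) does not matter because that carbon becomes the aromatic C–OH carbon.

Step 8
Reactants: 11 methyl 4-{[4-(but-2-ynoyloxy)-2-methoxy-6-methylbenzoyl]oxy}-2-hydroxy-6-methylbenzoate; 14 (1E)-1,3-dimethoxy-1-(trimethylsilyloxy)buta-1,3-diene (3 equiv)
Product: 17 methyl 2-hydroxy-4-({4-[(2-hydroxy-4-methoxy-6-methylbenzoyl)oxy]-2-methoxy-6-methylbenzoyl}oxy)-6-methylbenzoate, via trimethylsilyl ether 15 (not isolated), via silyl ketal cycloadduct 16 (not isolated)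
Conditions: N,O-bis(trimethylsilyl)acetamide (1.5 equiv), PhMe, 23 °C, 1 h; then 14, 120 °C (sealed tube), 24 h; then 1 M HCl/THF (1:4), 23 °C, 1 h
Reagents that add atoms: none
Why: Proposed new method: ring-last depside construction by Diels–Alder benzannulation of an aryl but-2-ynoate. The chelated phenol is first masked in the flask as its trimethylsilyl ether 15, so it can neither protonate the ketene acetal nor add to the ynoate. The electron-rich diene 14 (HOMO) then adds to the alkyne, whose LUMO is lowered by the aryloxycarbonyl group: the unsubstituted CH2 terminus (largest HOMO coefficient) bonds to the methyl-bearing β-carbon and the ketene-acetal carbon bonds to the α-carbon, giving the racemic cyclohexa-1,4-diene 16. Under acid the mixed methyl silyl ketal of 16 loses methanol to aromatise and both silyl ethers hydrolyse, so OH and CH3 end up ortho and OCH3 para to the ester carbon, exactly as in ring C. The di-ortho-substituted salicylate ester is thus made without any attack on a hindered carbonyl and without an O-protecting group; the only stereocentre (the ketal carbon of 16) is destroyed on aromatisation. The closest known reaction type is the Diels–Alder/aromatisation of alkyl alk-2-ynoates and macrocyclic ynoate lactones with 1,3-dioxygenated silyloxy dienes to give resorcylate esters, which has not been shown for aryl alkynoates or used to form a depside.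

## Compound list

1 | methyl 2,4-dihydroxy-6-methylbenzoate (methyl orsellinate) | COC(=O)c1c(C)cc(O)cc1O | starting material
2 | methyl 4-(benzyloxy)-2-hydroxy-6-methylbenzoate | COC(=O)c1c(C)cc(OCc2ccccc2)cc1O | intermediate
3 | methyl 4-(benzyloxy)-2-methoxy-6-methylbenzoate | COC(=O)c1c(C)cc(OCc2ccccc2)cc1OC | intermediate
4 | potassium 4-(benzyloxy)-2-methoxy-6-methylbenzoate (not isolated) | [K+].[O-]C(=O)c1c(C)cc(OCc2ccccc2)cc1OC | intermediate
5 | 4-(benzyloxy)-2-methoxy-6-methylbenzoic acid | OC(=O)c1c(C)cc(OCc2ccccc2)cc1OC | intermediate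
6 | 4-(benzyloxy)-2-methoxy-6-methylbenzoic trifluoroacetic anhydride (not isolated) | O=C(OC(=O)C(F)(F)F)c1c(C)cc(OCc2ccccc2)cc1OC | intermediate
7 | methyl 4-{[4-(benzyloxy)-2-methoxy-6-methylbenzoyl]oxy}-2-hydroxy-6-methylbenzoate | COC(=O)c1c(C)cc(OC(=O)c2c(C)cc(OCc3ccccc3)cc2OC)cc1O | intermediate
8 | methyl 2-hydroxy-4-[(4-hydroxy-2-methoxy-6-methylbenzoyl)oxy]-6-methylbenzoate | COC(=O)c1c(C)cc(OC(=O)c2c(C)cc(O)cc2OC)cc1O | intermediate
9 | but-2-ynoic acid | CC#CC(=O)O | starting material
10 | O-(but-2-ynoyl)-N,N'-dicyclohexylisourea (not isolated) | CC#CC(=O)OC(=NC1CCCCC1)NC1CCCCC1 | intermediate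
11 | methyl 4-{[4-(but-2-ynoyloxy)-2-methoxy-6-methylbenzoyl]oxy}-2-hydroxy-6-methylbenzoate | COC(=O)c1c(C)cc(OC(=O)c2c(C)cc(OC(=O)C#CC)cc2OC)cc1O | intermediate
12 | methyl (2E)-3-methoxybut-2-enoate | CO/C(C)=C/C(=O)OC | starting material
13 | lithium (1Z)-1,3-dimethoxybuta-1,3-dien-1-olate (not isolated) | [Li+].[O-]/C(OC)=C/C(OC)=C | intermediate
14 | (1E)-1,3-dimethoxy-1-(trimethylsilyloxy)buta-1,3-diene (major isomer drawn; used as obtained) | C=C(OC)/C=C(\OC)O[Si](C)(C)C | intermediate
15 | methyl 4-{[4-(but-2-ynoyloxy)-2-methoxy-6-methylbenzoyl]oxy}-2-methyl-6-(trimethylsilyloxy)benzoate (not isolated) | COC(=O)c1c(C)cc(OC(=O)c2c(C)cc(OC(=O)C#CC)cc2OC)cc1O[Si](C)(C)C | intermediate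
16 | methyl 4-{[4-({[4,6-dimethoxy-2-methyl-6-(trimethylsilyloxy)cyclohexa-1,4-dien-1-yl]carbonyl}oxy)-2-methoxy-6-methylbenzoyl]oxy}-2-methyl-6-(trimethylsilyloxy)benzoate (racemic at the ketal carbon; not isolated) | COC(=O)c1c(C)cc(OC(=O)c2c(C)cc(OC(=O)C3=C(C)CC(OC)=CC3(OC)O[Si](C)(C)C)cc2OC)cc1O[Si](C)(C)C | intermediate
17 | methyl 2-hydroxy-4-({4-[(2-hydroxy-4-methoxy-6-methylbenzoyl)oxy]-2-methoxy-6-methylbenzoyl}oxy)-6-methylbenzoate (CNP0357736.0, achiral) | COC(=O)c1c(C)cc(OC(=O)c2c(C)cc(OC(=O)c3c(C)cc(OC)cc3O)cc2OC)cc1O | target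

## Step count and risks

Total steps: 8. Longest linear sequence: 7 steps (steps 1, 2, 3, 4, 5, 6, 8; compounds 1 → 2 → 3 → 5 → 7 → 8 → 11 → 17). Step 7 is a one-step side branch.

**Most likely to fail, first: step 8 (the proposed new benzannulation).** The β-methyl ynoate may add too slowly, the diene may decompose at 120 °C, or the ketal may lose the silyloxy group and give the 2-methoxy ring. The fallback is the classical protected-acid depside coupling, all known chemistry. It sets out from 8 (the acid partner is grown from 1) and comes back to the route at 17.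
- Selective 4-O-methylation of 1 (MeI 1.05 equiv, K2CO3, acetone, 56 °C) gives methyl 2-hydroxy-4-methoxy-6-methylbenzoate F1.
- Benzylation of the chelated phenol (BnBr, K2CO3, DMF, 70 °C) gives methyl 2-(benzyloxy)-4-methoxy-6-methylbenzoate F2.
- KOH in DMSO/H2O at 90 °C gives potassium 2-(benzyloxy)-4-methoxy-6-methylbenzoate F3, and cold HCl then gives 2-(benzyloxy)-4-methoxy-6-methylbenzoic acid F4.
- (CF3CO)2O in PhMe at 23 °C converts F4 into 2-(benzyloxy)-4-methoxy-6-methylbenzoic trifluoroacetic anhydride F5, which acylates the free ring B 4-OH of 8 to give methyl 4-[(4-{[2-(benzyloxy)-4-methoxy-6-methylbenzoyl]oxy}-2-methoxy-6-methylbenzoyl)oxy]-2-hydroxy-6-methylbenzoate F6.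
- Hydrogenolysis (H2, 10% Pd/C, EtOAc) of F6 gives 17.

**Second: step 4 (coupling of the di-ortho-substituted acid).** Under the acidic mixed-anhydride conditions the electron-rich ring A could be C-acylated, or conversion could be low. The fallback changes to an isolated acyl chloride and a phenoxide nucleophile under basic conditions. It sets out from 5 and comes back at 7: (COCl)2 with catalytic DMF in CH2Cl2 at 0 → 23 °C gives 4-(benzyloxy)-2-methoxy-6-methylbenzoyl chloride F7, which is added to 1 and K2CO3 in acetone at 0 → 23 °C, where the more acidic 4-OH is acylated as its phenoxide to give 7.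

**Third: step 3 (hydrolysis of the hindered methyl ester).** Hydroxide attack at the shielded carbonyl may be slow, and forcing it risks decarboxylation. The fallback cleaves the alkyl–oxygen bond instead, which is indifferent to the ortho substituents. It sets out from 3 and comes back at 5: NaSPh (3 equiv) in DMF at 80 °C demethylates the ester by substitution at the methyl carbon to give sodium 4-(benzyloxy)-2-methoxy-6-methylbenzoate F8, and cold 2 M HCl then gives 5. The aryl methyl and benzyl ethers survive at this temperature.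

## Further compounds

F1 | step 8 | methyl 2-hydroxy-4-methoxy-6-methylbenzoate | COC(=O)c1c(C)cc(OC)cc1O
F2 | step 8 | methyl 2-(benzyloxy)-4-methoxy-6-methylbenzoate | COC(=O)c1c(C)cc(OC)cc1OCc2ccccc2
F3 | step 8 | potassium 2-(benzyloxy)-4-methoxy-6-methylbenzoate | [K+].[O-]C(=O)c1c(C)cc(OC)cc1OCc2ccccc2
F4 | step 8 | 2-(benzyloxy)-4-methoxy-6-methylbenzoic acid | OC(=O)c1c(C)cc(OC)cc1OCc2ccccc2
F5 | step 8 | 2-(benzyloxy)-4-methoxy-6-methylbenzoic trifluoroacetic anhydride | O=C(OC(=O)C(F)(F)F)c1c(C)cc(OC)cc1OCc2ccccc2
F6 | step 8 | methyl 4-[(4-{[2-(benzyloxy)-4-methoxy-6-methylbenzoyl]oxy}-2-methoxy-6-methylbenzoyl)oxy]-2-hydroxy-6-methylbenzoate | COC(=O)c1c(C)cc(OC(=O)c2c(C)cc(OC(=O)c3c(C)cc(OC)cc3OCc4ccccc4)cc2OC)cc1O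
F7 | step 4 | 4-(benzyloxy)-2-methoxy-6-methylbenzoyl chloride | O=C(Cl)c1c(C)cc(OCc2ccccc2)cc1OC
F8 | step 3 | sodium 4-(benzyloxy)-2-methoxy-6-methylbenzoate | [Na+].[O-]C(=O)c1c(C)cc(OCc2ccccc2)cc1OC
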